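## Retrosynthetic overview

1. Target 23 ⇐ NaBH4 reduction of apo-aldehyde 22 ⇐ Wittig reaction (C11=C12) of the furanoid C15 phosphonium salt 19 with the symmetrical C10 dialdehyde 20.
2. 19 ⇐ keto-dihydrofuran 15: C3–OH by equatorial hydride delivery, C6=C7 by dehydration of an angular tertiary alcohol, gem-dimethyl by conjugate methylation of enone 12.
3. Key step: 12 ⇐ dienone 11 by a symmetry-breaking intramolecular oxa-Michael addition, in which the C8 carbinol selects one of two identical enone arms and sets C5.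
4. 11 ⇐ quinone monoketal 6 + enone 3 (aldol for C6–C7, CBS reduction for C8); 6 ⇐ oxidative dearomatisation of 2,6-dimethylphenol 4.
5. Ring order: the carbocycle is the former arene and is present from the start; the oxygen ring is closed onto it in the key step.

Assumption: atom labels C1–C15' follow carotenoid numbering (ring C1–C6, furan carbons C7/C8, chain from C9), and 1, 2 and 20 are taken as catalogue compounds.

## Route

Step 1
Reactants: 1 (tert-butyldimethylsilyloxy)acetaldehyde; 2 3-(triphenylphosphoranylidene)butan-2-one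
Product: 3 (3E)-5-[(tert-butyldimethylsilyl)oxy]-3-methylpent-3-en-2-one
Conditions: PhMe, 90 °C
Reagents that add atoms: none
Why: Wittig olefination with a ketone-stabilised ylide gives the (E)-trisubstituted enone, which already holds C7–C11 and the C9 methyl with the C9=C10 geometry of the target.

Step 2
Reactants: 4 2,6-dimethylphenol
Product: 6 4,4-dimethoxy-2,6-dimethylcyclohexa-2,5-dien-1-one, via 4-methoxy-2,6-dimethylphenol 5 (not isolated)
Conditions: PhI(OAc)2 (2.2 equiv), MeOH, 0 °C → rt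
Reagents that add atoms: methanol, CO
Why: Oxidative dearomatisation by hypervalent iodine with two methanol captures at the free para position gives the symmetrical quinone monoketal, which masks the future C3 carbonyl and leaves only the methyl-flanked carbonyl (future C6) open to nucleophiles.

Step 3
Reactants: 3 (3E)-5-[(tert-butyldimethylsilyl)oxy]-3-methylpent-3-en-2-one; 6 4,4-dimethoxy-2,6-dimethylcyclohexa-2,5-dien-1-one
Product: 9 (3E)-5-[(tert-butyldimethylsilyl)oxy]-1-(1-hydroxy-4,4-dimethoxy-2,6-dimethylcyclohexa-2,5-dien-1-yl)-3-methylpent-3-en-2-one, via lithium enolate 7 (not isolated), via lithium aldolate 8 (not isolated)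
Conditions: LiN(iPr)2, THF, −78 °C (3 added to base); then 6, −78 °C; AcOH quench at −78 °C
Reagents that add atoms: none
Why: Kinetic deprotonation at the acetyl methyl and aldol-type 1,2-addition of the lithium enolate to the only free carbonyl of the monoketal forms the C6–C7 bond, the cold acidic quench preventing retro-aldol; no stereocentre arises because the ring is still symmetrical.

Step 4
Reactants: 9 (3E)-5-[(tert-butyldimethylsilyl)oxy]-1-(1-hydroxy-4,4-dimethoxy-2,6-dimethylcyclohexa-2,5-dien-1-yl)-3-methylpent-3-en-2-one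
Product: 10 (2S,3E)-5-[(tert-butyldimethylsilyl)oxy]-1-(1-hydroxy-4,4-dimethoxy-2,6-dimethylcyclohexa-2,5-dien-1-yl)-3-methylpent-3-en-2-ol
Conditions: (R)-1-methyl-3,3-diphenyltetrahydro-1H,3H-pyrrolo[1,2-c][1,3,2]oxazaborole (0.2 equiv), catecholborane (2.5 equiv), PhMe, −78 °C
Reagents that add atoms: none
Why: Corey–Bakshi–Shibata reduction in which the α-methylalkenyl group acts as the large substituent, so the (R)-oxazaborolidine gives the (S)-carbinol (future C8); catecholborane is used because, once bound to the tertiary hydroxyl, it carries no hydride for an unselective intramolecular reduction.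

Step 5
Reactants: 10 (2S,3E)-5-[(tert-butyldimethylsilyl)oxy]-1-(1-hydroxy-4,4-dimethoxy-2,6-dimethylcyclohexa-2,5-dien-1-yl)-3-methylpent-3-en-2-ol
Product: 12 (2S,3aR,7aR)-2-[(2E)-4-[(tert-butyldimethylsilyl)oxy]but-2-en-2-yl]-3a-hydroxy-4,7a-dimethyl-3,3a,7,7a-tetrahydro-1-benzofuran-6(2H)-one, via quinol dienone 11 (not isolated)
Conditions: AcOH/H2O/THF, rt; concentrate; then 1,8-diazabicyclo[5.4.0]undec-7-ene (0.3 equiv), PhMe, rt → 40 °C
Reagents that add atoms: water, O
Why: Proposed new method: acid hydrolysis of the ketal unmasks the symmetrical 4-hydroxycyclohexa-2,5-dienone, and base-catalysed, reversible 5-exo oxa-Michael addition of the C8 hydroxyl to one of the two β-methyl enone arms breaks the symmetry, the necessarily cis-fused product with the side chain on the convex face (syn to the angular methyl and hydroxyl, away from the carbocycle) being expected as the thermodynamic sink so that the (S)-carbinol fixes C5 as R; the closest known reaction type is the oxa-Michael ring closure of 4-hydroxy-4-(2-hydroxyethyl)cyclohexa-2,5-dienones to cis-fused tetrahydrobenzofuranones, here extended to a β,β-disubstituted acceptor and to control by a carbinol stereocentre in the tether.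

Step 6
Reactants: 12 (2S,3aR,7aR)-2-[(2E)-4-[(tert-butyldimethylsilyl)oxy]but-2-en-2-yl]-3a-hydroxy-4,7a-dimethyl-3,3a,7,7a-tetrahydro-1-benzofuran-6(2H)-one
Product: 14 (2S,3aR,7aR)-2-[(2E)-4-[(tert-butyldimethylsilyl)oxy]but-2-en-2-yl]-3a-hydroxy-4,4,7a-trimethylhexahydro-1-benzofuran-6(2H)-one, via bis-silyl enol ether 13 (not isolated)
Conditions: Me2CuLi (5 equiv, from MeLi and CuI), Me3SiCl (6 equiv), THF, −78 → 0 °C; then K2CO3, MeOH, 0 °C
Reagents that add atoms: lithium dimethylcuprate, [Li+].C[Cu-]C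
Why: Me3SiCl-accelerated Gilman conjugate addition to the remaining β-methyl enone builds the gem-dimethyl carbon C1 (no new stereocentre), and methanolysis removes both trimethylsilyl groups while the primary silyl ether stays.

Step 7
Reactants: 14 (2S,3aR,7aR)-2-[(2E)-4-[(tert-butyldimethylsilyl)oxy]but-2-en-2-yl]-3a-hydroxy-4,4,7a-trimethylhexahydro-1-benzofuran-6(2H)-one
Product: 15 (2S,7aR)-2-[(2E)-4-[(tert-butyldimethylsilyl)oxy]but-2-en-2-yl]-4,4,7a-trimethyl-2,4,5,7a-tetrahydro-1-benzofuran-6(7H)-one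
Conditions: Et3N(+)SO2N(−)CO2Me (Burgess reagent), PhMe, 70 °C
Reagents that add atoms: none
Why: Burgess syn-elimination of the angular tertiary alcohol can only go towards C7 because C1 and C5 are quaternary, which gives the C6=C7 bond of the 2,5-dihydrofuran under neutral conditions without touching C5 or C8.

Step 8
Reactants: 15 (2S,7aR)-2-[(2E)-4-[(tert-butyldimethylsilyl)oxy]but-2-en-2-yl]-4,4,7a-trimethyl-2,4,5,7a-tetrahydro-1-benzofuran-6(7H)-one
Product: 17 (2S,6S,7aR)-2-[(2E)-4-hydroxybut-2-en-2-yl]-4,4,7a-trimethyl-2,4,5,6,7,7a-hexahydro-1-benzofuran-6-ol, via silyl ether alcohol 16 (not isolated)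
Conditions: Li[HB(s-Bu)3], THF, −78 °C; MeOH; then Bu4NF, THF, 0 °C → rt
Reagents that add atoms: none
Why: Substrate-controlled ketone reduction in which the bulky hydride attacks equatorially because the axial path is blocked by the syn-axial methyls on C1 and C5, giving the axial (3S) alcohol cis to the C5 methyl, after which fluoride removes the silyl ether in the same flask.

Step 9
Reactants: 17 (2S,6S,7aR)-2-[(2E)-4-hydroxybut-2-en-2-yl]-4,4,7a-trimethyl-2,4,5,6,7,7a-hexahydro-1-benzofuran-6-ol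
Product: 19 {(2E)-3-[(2S,6S,7aR)-6-hydroxy-4,4,7a-trimethyl-2,4,5,6,7,7a-hexahydro-1-benzofuran-2-yl]but-2-en-1-yl}triphenylphosphonium bromide, via allylic bromide 18 (not isolated)
Conditions: CBr4, PPh3 (1.1 equiv each), NaHCO3, MeCN, 0 °C; then PPh3 (1.3 equiv), rt
Reagents that add atoms: triphenylphosphine, c1ccc(cc1)P(c1ccccc1)c1ccccc1; carbon tetrabromide, BrC(Br)(Br)Br
Why: Appel bromination is selective for the primary allylic alcohol over the hindered axial secondary one under neutral conditions that spare the acid-labile bis-allylic ether at C8, and SN2 displacement by PPh3 then gives the phosphonium salt.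

Step 10
Reactants: 19 {(2E)-3-[(2S,6S,7aR)-6-hydroxy-4,4,7a-trimethyl-2,4,5,6,7,7a-hexahydro-1-benzofuran-2-yl]but-2-en-1-yl}triphenylphosphonium bromide; 20 (2E,4E,6E)-2,7-dimethylocta-2,4,6-trienedial (3 equiv)
Product: 22 (2E,4E,6E,8E,10E)-11-[(2S,6S,7aR)-6-hydroxy-4,4,7a-trimethyl-2,4,5,6,7,7a-hexahydro-1-benzofuran-2-yl]-2,7-dimethyldodeca-2,4,6,8,10-pentaenal, via phosphorus ylide 21 (not isolated)
Conditions: NaOMe, CH2Cl2/MeOH, 0 °C → rt; then heptane, 90 °C, dark
Reagents that add atoms: none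
Why: Wittig olefination of the semi-stabilised allylic ylide, generated in the presence of excess symmetrical dialdehyde so that it is trapped at once and condenses only once, forms C11=C12, and heating converts the hindered Z isomer into the all-E polyene.

Step 11
Reactants: 22 (2E,4E,6E,8E,10E)-11-[(2S,6S,7aR)-6-hydroxy-4,4,7a-trimethyl-2,4,5,6,7,7a-hexahydro-1-benzofuran-2-yl]-2,7-dimethyldodeca-2,4,6,8,10-pentaenal
Product: 23 (2E,4E,6E,8E,10E)-11-[(2S,6S,7aR)-6-hydroxy-4,4,7a-trimethyl-2,4,5,6,7,7a-hexahydro-1-benzofuran-2-yl]-2,7-dimethyldodeca-2,4,6,8,10-pentaen-1-ol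
Conditions: NaBH4, MeOH/THF, 0 °C
Reagents that add atoms: none
Why: Chemoselective 1,2-reduction of the conjugated aldehyde by borohydride gives the primary allylic alcohol without touching the polyene or any stereocentre.

## Compound list

1 | (tert-butyldimethylsilyloxy)acetaldehyde | O=CCO[Si](C)(C)C(C)(C)C | starting material
2 | 3-(triphenylphosphoranylidene)butan-2-one | CC(=O)C(C)=P(c1ccccc1)(c1ccccc1)c1ccccc1 | starting material
3 | (3E)-5-[(tert-butyldimethylsilyl)oxy]-3-methylpent-3-en-2-one | CC(=O)/C(C)=C/CO[Si](C)(C)C(C)(C)C | intermediate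
4 | 2,6-dimethylphenol | Cc1cccc(C)c1O | starting material
5 | 4-methoxy-2,6-dimethylphenol | COc1cc(C)c(O)c(C)c1 | intermediate
6 | 4,4-dimethoxy-2,6-dimethylcyclohexa-2,5-dien-1-one | COC1(OC)C=C(C)C(=O)C(C)=C1 | intermediate
7 | lithium (3E)-5-[(tert-butyldimethylsilyl)oxy]-3-methylpenta-1,3-dien-2-olate | [Li]OC(=C)/C(C)=C/CO[Si](C)(C)C(C)(C)C | intermediate
8 | lithium 1-[(3E)-5-[(tert-butyldimethylsilyl)oxy]-3-methyl-2-oxopent-3-en-1-yl]-4,4-dimethoxy-2,6-dimethylcyclohexa-2,5-dien-1-olate | COC1(OC)C=C(C)C(O[Li])(CC(=O)/C(C)=C/CO[Si](C)(C)C(C)(C)C)C(C)=C1 | intermediate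
9 | (3E)-5-[(tert-butyldimethylsilyl)oxy]-1-(1-hydroxy-4,4-dimethoxy-2,6-dimethylcyclohexa-2,5-dien-1-yl)-3-methylpent-3-en-2-one | COC1(OC)C=C(C)C(O)(CC(=O)/C(C)=C/CO[Si](C)(C)C(C)(C)C)C(C)=C1 | intermediate
10 | (2S,3E)-5-[(tert-butyldimethylsilyl)oxy]-1-(1-hydroxy-4,4-dimethoxy-2,6-dimethylcyclohexa-2,5-dien-1-yl)-3-methylpent-3-en-2-ol | COC1(OC)C=C(C)C(O)(C[C@H](O)/C(C)=C/CO[Si](C)(C)C(C)(C)C)C(C)=C1 | intermediate
11 | 4-hydroxy-4-[(2S,3E)-5-[(tert-butyldimethylsilyl)oxy]-2-hydroxy-3-methylpent-3-en-1-yl]-3,5-dimethylcyclohexa-2,5-dien-1-one | O=C1C=C(C)C(O)(C[C@H](O)/C(C)=C/CO[Si](C)(C)C(C)(C)C)C(C)=C1 | intermediate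
12 | (2S,3aR,7aR)-2-[(2E)-4-[(tert-butyldimethylsilyl)oxy]but-2-en-2-yl]-3a-hydroxy-4,7a-dimethyl-3,3a,7,7a-tetrahydro-1-benzofuran-6(2H)-one | [C@@H]1(/C(C)=C/CO[Si](C)(C)C(C)(C)C)C[C@@]2(O)C(C)=CC(=O)C[C@@]2(C)O1 | intermediate
13 | (2S,3aR,7aR)-2-[(2E)-4-[(tert-butyldimethylsilyl)oxy]but-2-en-2-yl]-4,4,7a-trimethyl-3a,6-bis(trimethylsilyloxy)-2,3,3a,4,7,7a-hexahydro-1-benzofuran | [C@@H]1(/C(C)=C/CO[Si](C)(C)C(C)(C)C)C[C@@]2(O[Si](C)(C)C)C(C)(C)C=C(O[Si](C)(C)C)C[C@@]2(C)O1 | intermediate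
14 | (2S,3aR,7aR)-2-[(2E)-4-[(tert-butyldimethylsilyl)oxy]but-2-en-2-yl]-3a-hydroxy-4,4,7a-trimethylhexahydro-1-benzofuran-6(2H)-one | [C@@H]1(/C(C)=C/CO[Si](C)(C)C(C)(C)C)C[C@@]2(O)C(C)(C)CC(=O)C[C@@]2(C)O1 | intermediate
15 | (2S,7aR)-2-[(2E)-4-[(tert-butyldimethylsilyl)oxy]but-2-en-2-yl]-4,4,7a-trimethyl-2,4,5,7a-tetrahydro-1-benzofuran-6(7H)-one | [C@@H]1(/C(C)=C/CO[Si](C)(C)C(C)(C)C)C=C2C(C)(C)CC(=O)C[C@@]2(C)O1 | intermediate
16 | (2S,6S,7aR)-2-[(2E)-4-[(tert-butyldimethylsilyl)oxy]but-2-en-2-yl]-4,4,7a-trimethyl-2,4,5,6,7,7a-hexahydro-1-benzofuran-6-ol | [C@@H]1(/C(C)=C/CO[Si](C)(C)C(C)(C)C)C=C2C(C)(C)C[C@H](O)C[C@@]2(C)O1 | intermediate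
17 | (2S,6S,7aR)-2-[(2E)-4-hydroxybut-2-en-2-yl]-4,4,7a-trimethyl-2,4,5,6,7,7a-hexahydro-1-benzofuran-6-ol | [C@@H]1(/C(C)=C/CO)C=C2C(C)(C)C[C@H](O)C[C@@]2(C)O1 | intermediate
18 | (2S,6S,7aR)-2-[(2E)-4-bromobut-2-en-2-yl]-4,4,7a-trimethyl-2,4,5,6,7,7a-hexahydro-1-benzofuran-6-ol | [C@@H]1(/C(C)=C/CBr)C=C2C(C)(C)C[C@H](O)C[C@@]2(C)O1 | intermediate
19 | {(2E)-3-[(2S,6S,7aR)-6-hydroxy-4,4,7a-trimethyl-2,4,5,6,7,7a-hexahydro-1-benzofuran-2-yl]but-2-en-1-yl}triphenylphosphonium bromide | [Br-].[C@@H]1(/C(C)=C/C[P+](c3ccccc3)(c3ccccc3)c3ccccc3)C=C2C(C)(C)C[C@H](O)C[C@@]2(C)O1 | intermediate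
20 | (2E,4E,6E)-2,7-dimethylocta-2,4,6-trienedial | O=C/C(C)=C/C=C/C=C(\C)C=O | starting material
21 | (2S,6S,7aR)-4,4,7a-trimethyl-2-[(2E)-4-(triphenylphosphoranylidene)but-2-en-2-yl]-2,4,5,6,7,7a-hexahydro-1-benzofuran-6-ol | [C@@H]1(/C(C)=C/C=P(c3ccccc3)(c3ccccc3)c3ccccc3)C=C2C(C)(C)C[C@H](O)C[C@@]2(C)O1 | intermediate
22 | (2E,4E,6E,8E,10E)-11-[(2S,6S,7aR)-6-hydroxy-4,4,7a-trimethyl-2,4,5,6,7,7a-hexahydro-1-benzofuran-2-yl]-2,7-dimethyldodeca-2,4,6,8,10-pentaenal | CC(/C=C/C=C(\C)[C@@H]1C=C2C(C)(C)C[C@H](O)C[C@@]2(C)O1)=C\C=C\C=C(/C)C=O | intermediate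
23 | (2E,4E,6E,8E,10E)-11-[(2S,6S,7aR)-6-hydroxy-4,4,7a-trimethyl-2,4,5,6,7,7a-hexahydro-1-benzofuran-2-yl]-2,7-dimethyldodeca-2,4,6,8,10-pentaen-1-ol | CC(/C=C/C=C(\C)[C@@H]1C=C2C(C)(C)C[C@H](O)C[C@@]2(C)O1)=C\C=C\C=C(/C)CO | target

## Step count and risks

Total step count: 11. Longest linear sequence: 10 steps (4 → 6 → 9 → 10 → 12 → 14 → 15 → 17 → 19 → 22 → 23).

Most likely to fail, step 5: the oxa-Michael closure onto a β-methyl enone may lie unfavourably at equilibrium or give a poor ratio of the two arm-selective diastereomers. The fallback sets out from 10 and replaces the reversible conjugate addition by an irreversible, kinetically controlled ether closure before the enone exists. N-iodosuccinimide/NaHCO3 in MeCN at −20 °C effects 5-exo iodoetherification of the C8 hydroxyl onto one ring alkene (oxygen to the methyl-bearing carbon) to give the iodo ether ketal F3. Bu3SnH with Et3B/air removes the iodine to give the bicyclic ether ketal F4 (a radical step, chosen because a metal enolate would expel the β-alkoxy group). AcOH/H2O/THF then unmasks the enone, and the sequence comes back to the route at 12.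

Second, step 3: a ketone enolate adding to a carbonyl flanked by two methyl-bearing alkene carbons may be slow and reversible. The fallback sets out from 3 and makes the addition reductive and irreversible. Me3SiOTf/Et3N gives the silyloxydiene F1, N-bromosuccinimide gives the bromomethyl ketone F2, and SmI2 (2 equiv, THF, −78 °C) turns F2 into a samarium enolate that adds to 6 in a Reformatsky-type aldol. It comes back to the route at 9.

Third, step 6: the cuprate has to form a quaternary carbon next to the fully substituted C6 and may stall or trigger retro-oxa-Michael opening. The fallback sets out from 12 and delivers the second methyl as a methylene. Dimethylsulfoxonium methylide (Me3S(O)I, NaH, DMSO) cyclopropanates the enone to the cyclopropyl ketone F5 (either cyclopropane face serves). SmI2 in THF with t-BuOH then cleaves the exocyclic cyclopropane bond that overlaps with the carbonyl, turning the methylene into the second methyl on C1. It comes back to the route at 14.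

Further compounds
F1 | step 3 | tert-butyldimethyl{[(2E)-3-methyl-4-(trimethylsilyloxy)penta-2,4-dien-1-yl]oxy}silane | C=C(O[Si](C)(C)C)/C(C)=C/CO[Si](C)(C)C(C)(C)C
F2 | step 3 | (3E)-1-bromo-5-[(tert-butyldimethylsilyl)oxy]-3-methylpent-3-en-2-one | BrCC(=O)/C(C)=C/CO[Si](C)(C)C(C)(C)C
F3 | step 5 | (2S,3aR,7R,7aS)-2-[(2E)-4-[(tert-butyldimethylsilyl)oxy]but-2-en-2-yl]-7-iodo-6,6-dimethoxy-4,7a-dimethyl-2,3,7,7a-tetrahydro-1-benzofuran-3a(6H)-ol | [C@@H]1(/C(C)=C/CO[Si](C)(C)C(C)(C)C)C[C@@]2(O)C(C)=CC(OC)(OC)[C@H](I)[C@@]2(C)O1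
F4 | step 5 | (2S,3aR,7aR)-2-[(2E)-4-[(tert-butyldimethylsilyl)oxy]but-2-en-2-yl]-6,6-dimethoxy-4,7a-dimethyl-2,3,7,7a-tetrahydro-1-benzofuran-3a(6H)-ol | [C@@H]1(/C(C)=C/CO[Si](C)(C)C(C)(C)C)C[C@@]2(O)C(C)=CC(OC)(OC)C[C@@]2(C)O1
F5 | step 6 | cyclopropyl ketone from methylene transfer to the C1=C2 bond of 12 (cyclopropane configuration not fixed) | [C@@H]1(/C(C)=C/CO[Si](C)(C)C(C)(C)C)C[C@@]2(O)C3(C)CC3C(=O)C[C@@]2(C)O1
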